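**Assumptions**
- The target is cis-(5S,8R), as read from the SMILES.
- The (R)-diphenylprolinol silyl ether is assumed to give the 3S aldehyde (5). The catalyst sense is settled in a pilot run.
- Kinetic LDA deprotonation of methoxyacetone is assumed to occur at its CH3 group.

**Retrosynthesis**
1. C8 (OMe) is set last, by face-selective hydrogenation of the cyclic enol ether C7=C8(OMe) conjugated to the N-methoxy-4-pyridone. H2 is delivered anti to the C5 octyl group, so OMe ends up cis to octyl.
2. The pyridone ring is closed by a Camps-type cyclization of an N-methoxy-N-acetyl enaminone. That enaminone comes from a β-chlorodienone plus N-methoxyacetamide.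
3. The carbocycle is built first. An organocatalytic Michael addition of a symmetrical bis(methoxyacetyl)methane to (E)-undec-2-enal sets C5, and a Robinson-type aldol condensation then forms the 2-methoxycyclohexenone (C7–C8 bond).
4. The diketone comes from a crossed Claisen of methoxyacetone with methyl methoxyacetate. Ring order: carbocycle first, then pyridone.

---

**Step 1**
Reactants: 1 methoxyacetone; 2 methyl methoxyacetate
Product: 3 1,5-dimethoxypentane-2,4-dione
Conditions: LDA (2.1 equiv), THF, −78 → 0 °C; aq. NH4Cl
Reagents that add atoms: none (the acyl donor 2 is numbered)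
Why: Crossed Claisen condensation. The kinetic CH3-enolate of 1 acylates ester 2, and the second equivalent of enolate deprotonates the product diketone to drive the reaction. The product is symmetrical, so the later aldol has no regiochemical choice. No stereocenter is formed.

**Step 2**
Reactants: 3 1,5-dimethoxypentane-2,4-dione (1.2 equiv); 4 (E)-undec-2-enal
Product: 5 (3S)-3-(1,5-dimethoxy-2,4-dioxopentan-3-yl)undecanal (may sit as the cyclic hemiacetal)
Conditions: (R)-diphenylprolinol TMS ether (10 mol %), PhCO2H (10 mol %), toluene, 25 °C
Reagents that add atoms: none (4 is numbered)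
Why: Iminium-ion (Jørgensen–Hayashi) Michael addition. The bulky silyloxy-diarylmethyl group shields one face of the (E)-iminium, which sets the octyl-bearing carbon (future C5, 3S). The central carbon of 3 carries two identical acyl groups, so it is not stereogenic.

**Step 3**
Reactants: 5
Product: 6 (5S)-2-methoxy-6-(2-methoxyacetyl)-5-octylcyclohex-2-en-1-one (C6 is epimerizable and mostly enolized)
Conditions: TsOH·H2O (10 mol %), PhMe, 4 Å MS, 50 °C
Reagents that add atoms: none (loses H2O)
Why: Robinson-type intramolecular aldol condensation. The 1,5-dicarbonyl 5 closes through the CH2OMe enol onto the aldehyde, and dehydration gives the α-methoxy enone. Acid is used to avoid base-mediated retro-Michael racemization of C5; C5 is not touched.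

**Step 4**
Reactants: 6
Product: 7 1-[(6S)-2-chloro-3-methoxy-6-octylcyclohexa-1,3-dien-1-yl]-2-methoxyethan-1-one
Conditions: (COCl)2 (1.5 equiv), DMF (cat.), 2,6-lutidine (2 equiv), CH2Cl2, 0 → 25 °C
Reagents that add atoms: oxalyl chloride, ClC(=O)C(=O)Cl (source of Cl)
Why: Vilsmeier-type conversion of the ring enol of the β-diketone into a β-chlorovinyl ketone. The ring enol is favored because it is conjugated with the C7=C8 enol ether. Lutidine protects the enol ether from HCl, and the diene is handled under Ar. No stereocenter changes.

**Step 5**
Reactants: 7; 8 N-methoxyacetamide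
Product: 9 N-[(3S)-6-methoxy-2-(2-methoxyacetyl)-3-octylcyclohexa-1,5-dien-1-yl]-N-methoxyacetamide
Conditions: Cs2CO3 (1.5 equiv), MeCN, 40 °C
Reagents that add atoms: N-methoxyacetamide, CC(=O)NOC (compound 8)
Why: Addition–elimination (SNV) of the amidate at the β-carbon of the vinylogous acid chloride. C5 is untouched.

**Step 6**
Reactants: 9
Product: 10 (5S)-1,3,8-trimethoxy-2-methyl-5-octyl-5,6-dihydroquinolin-4(1H)-one
Conditions: LiHMDS (1.3 equiv), THF, −78 → 0 °C; then AcOH, 25 °C
Reagents that add atoms: none (loses H2O)
Why: Camps-type cyclization, extended here from N-aryl amides to an N-methoxy enaminone. The more acidic α-methoxy ketone CH2 is enolized and attacks the N-acetyl carbonyl. Dehydration then aromatizes the ring to the N-methoxy-4-pyridone. C5 lies outside the acidic manifold.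

**Step 7**
Reactants: 10
Product: 11 Waltherione K, (5S,8R)-1,3,8-trimethoxy-2-methyl-5-octyl-5,6,7,8-tetrahydroquinolin-4(1H)-one
Conditions: H2 (50 bar), [Ir(cod)(iPr-PHOX)]BArF (2 mol %), CH2Cl2, 25 °C
Reagents that add atoms: none (H2 only)
Why: Proposed new method: cationic Ir–N,P syn-hydrogenation of the trisubstituted cyclic enol ether C7=C8(OMe) fused to an N-methoxy-4-pyridone. The closest known reaction is Crabtree/Pfaltz Ir-catalyzed hydrogenation of unfunctionalized trisubstituted olefins and enol ethers. The pyridone π-system and the peri N–OMe oxygen anchor the catalyst. The peri-strained, pseudoaxial C5 octyl blocks one face, so H2 adds to C8 from the opposite face. H at C8 is then trans to octyl and OMe is cis, giving (8R) with 5S. The ligand enantiomer is chosen to be matched to the 5S center.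

---

**Compound list**

1 | methoxyacetone | CC(=O)COC | starting material
2 | methyl methoxyacetate | COCC(=O)OC | starting material
3 | 1,5-dimethoxypentane-2,4-dione | COCC(=O)CC(=O)COC | intermediate
4 | (E)-undec-2-enal | CCCCCCCC/C=C/C=O | starting material
5 | (3S)-3-(1,5-dimethoxy-2,4-dioxopentan-3-yl)undecanal | CCCCCCCC[C@@H](CC=O)C(C(=O)COC)C(=O)COC | intermediate
6 | (5S)-2-methoxy-6-(2-methoxyacetyl)-5-octylcyclohex-2-en-1-one | CCCCCCCC[C@H]1CC=C(OC)C(=O)C1C(=O)COC | intermediate
7 | 1-[(6S)-2-chloro-3-methoxy-6-octylcyclohexa-1,3-dien-1-yl]-2-methoxyethan-1-one | CCCCCCCC[C@H]1CC=C(OC)C(Cl)=C1C(=O)COC | intermediate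
8 | N-methoxyacetamide | CC(=O)NOC | starting material
9 | N-[(3S)-6-methoxy-2-(2-methoxyacetyl)-3-octylcyclohexa-1,5-dien-1-yl]-N-methoxyacetamide | CCCCCCCC[C@H]1CC=C(OC)C(N(OC)C(C)=O)=C1C(=O)COC | intermediate
10 | (5S)-1,3,8-trimethoxy-2-methyl-5-octyl-5,6-dihydroquinolin-4(1H)-one | CCCCCCCC[C@H]1CC=C(OC)c2c1c(=O)c(OC)c(C)n2OC | intermediate
11 | Waltherione K, (5S,8R)-1,3,8-trimethoxy-2-methyl-5-octyl-5,6,7,8-tetrahydroquinolin-4(1H)-one | CCCCCCCC[C@H]1CC[C@@H](OC)c2c1c(=O)c(OC)c(C)n2OC | target

**Totals**
- Total steps: 7.
- Longest linear sequence: 7, from methoxyacetone (1) to 11.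

**Three steps most likely to fail**
1. **Step 7 (proposed new hydrogenation).** Risks are poor diastereoselectivity or enantioselectivity, catalyst poisoning by the pyridone, and dehydrogenative aromatization of 10 to the quinolone. Fallback: hydrolyze the enol ether (2 M HCl, THF) to the 8-oxo compound. Then run Noyori transfer hydrogenation (RuCl[(S,S)- or (R,R)-TsDPEN](p-cymene), HCO2H/Et3N, enantiomer chosen to give 8R). Finally methylate with MeI/Ag2O to give 11.
2. **Step 6 (Camps-type closure).** Risks are the competing 2-pyridone path, N-deacylation, and ring-opening acyl transfer. Fallback: treat 7 with MeONH2·HCl/Et3N to give the N-methoxy enaminone. C-acetylate its dianion (2.2 equiv LDA, N-acetylimidazole) at the α-methoxy CH2. Then close by acid cyclodehydration (TsOH, PhMe, 60 °C) to give 10.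
3. **Step 3 (Robinson-type aldol).** Risks are competing hemiacetal/4H-pyran formation and retro-Michael racemization of C5. Fallback: convert aldehyde 5 to its dimethyl acetal (HC(OMe)3, TsOH). Form the TMS dienol ether and run a TMSOTf-promoted intramolecular Mukaiyama-type aldol onto the oxocarbenium ion. Eliminate MeOH with DBU to give 6.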